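Ring A (the benzene ring: C1 bears the ketone, C2 OH, C3 the 4-methylpentyl chain, C4 OH, C5 and C6 H) is assembled de novo. C1 and C6 are the alkyne carbons of a terminal pyrrolyl ynone; C2, C3, C4 and C5 are the ester carbon, α-carbon, ketone carbon and methyl carbon of a 2-alkylated acetoacetate. One Diels–Alder benzannulation between the derived 1-methoxy-1,3-bis(trimethylsilyloxy)diene and the N-SEM-protected ynone forms C1–C2 and C5–C6, closes ring A with all four contiguous substituents in place and, by loss of methanol and the silyl groups, frees both phenols. Fluoride cleavage of SEM from the pyrrole (ring B) completes the synthesis.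

Key step: step 7

Assumption: the C=C geometries drawn for the silyl enol ether, the dienolate and the diene are chosen for definiteness; either isomer or a mixture should serve, because these double bonds end up inside aromatic ring A.

Step 1
Reactants: 1 methyl acetoacetate; 2 1-bromo-4-methylpentane
Product: 4 methyl 2-acetyl-6-methylheptanoate (racemic), via sodium enolate of methyl acetoacetate 3 (not isolated)
Conditions: NaH (1.0 equiv), THF, 0 °C; then 2 (0.9 equiv), NaI (10 mol %), reflux
Reagents that add atoms: none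
Why: Acetoacetic ester alkylation (SN2 of the stabilized sodium enolate on a primary bromide, assisted by Finkelstein exchange) is routine, a slight excess of keto ester should suppress dialkylation, and the new C2 stereocentre is racemic and disappears in step 2.

Step 2
Reactants: 4 methyl 2-acetyl-6-methylheptanoate
Product: 5 methyl (2Z)-2-(4-methylpentyl)-3-(trimethylsilyloxy)but-2-enoate
Conditions: Me3SiCl (1.5 equiv), Et3N (1.6 equiv), toluene, rt, 48–72 h; filtration under argon
Reagents that add atoms: chlorotrimethylsilane, C[Si](C)(C)Cl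
Why: Silyl enol ether formation at the ketone oxygen of an enolizable β-keto ester with Me3SiCl/Et3N is the standard first stage towards 1,3-bis(silyloxy)dienes, and it removes the stereocentre of 4.

Step 3
Reactants: 5 methyl (2Z)-2-(4-methylpentyl)-3-(trimethylsilyloxy)but-2-enoate
Product: 7 (1E)-1-methoxy-2-(4-methylpentyl)-1,3-bis(trimethylsilyloxy)buta-1,3-diene, via lithium 1-methoxy-2-(4-methylpentyl)-3-(trimethylsilyloxy)buta-1,3-dien-1-olate 6 (not isolated)
Conditions: LiN(i-Pr)2 (commercial solution, 1.3 equiv), THF, −78 °C; Me3SiCl (1.5 equiv), −78 °C → rt; hexane, filtration under argon; used crude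
Reagents that add atoms: chlorotrimethylsilane, C[Si](C)(C)Cl
Why: Kinetic γ-deprotonation of the vinylogous ester (only the C4 methyl gives an ester-conjugated dienolate) followed by O-silylation is the established silyl ketene acetal formation that delivers 2-alkyl-1,3-bis(silyloxy)dienes.

Step 4
Reactants: 8 4,5-dichloro-1H-pyrrole-2-carboxylic acid
Product: 9 4,5-dichloro-N-methoxy-N-methyl-1H-pyrrole-2-carboxamide
Conditions: MeNHOMe·HCl (1.5 equiv), EDC·HCl (1.3 equiv), HOBt, i-Pr2NEt (3 equiv), DMF, 0 °C → rt
Reagents that add atoms: N,O-dimethylhydroxylamine hydrochloride, CNOC.Cl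
Why: Carbodiimide-mediated amidation is mild enough to avoid the self-condensation that acid chlorides of N-unprotected pyrroles undergo, and the electron-poor ring N–H is too weak a nucleophile to compete.

Step 5
Reactants: 9 4,5-dichloro-N-methoxy-N-methyl-1H-pyrrole-2-carboxamide
Product: 11 4,5-dichloro-N-methoxy-N-methyl-1-{[2-(trimethylsilyl)ethoxy]methyl}pyrrole-2-carboxamide, via sodium 2,3-dichloro-5-[methoxy(methyl)carbamoyl]pyrrol-1-ide 10 (not isolated)
Conditions: NaH (1.2 equiv), THF–DMF, 0 °C; SEMCl (1.2 equiv), 0 °C → rt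
Reagents that add atoms: 2-(trimethylsilyl)ethoxymethyl chloride, C[Si](C)(C)CCOCCl
Why: N-alkylation of the irreversibly formed pyrrolide with the reactive chloromethyl ether (SN2) is standard, and the resulting N,O-acetal is inert to Grignard reagents and silyl ketene acetals and carries no acidic hydrogen.

Step 6
Reactants: 11 4,5-dichloro-N-methoxy-N-methyl-1-{[2-(trimethylsilyl)ethoxy]methyl}pyrrole-2-carboxamide; 12 ethynylmagnesium bromide
Product: 14 1-(4,5-dichloro-1-{[2-(trimethylsilyl)ethoxy]methyl}pyrrol-2-yl)prop-2-yn-1-one, via chelated bromomagnesium tetrahedral adduct 13 (not isolated)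
Conditions: HC≡CMgBr (0.5 M in THF, 2.5 equiv), THF, 0 °C → rt; inverse quench into cold 1 M HCl/Et2O
Reagents that add atoms: none
Why: Weinreb ketone synthesis, in which the magnesium chelate of the racemic tetrahedral adduct prevents over-addition, and the acidic inverse quench protonates the released N,O-dimethylhydroxylamine before it can add to the ynone.

Step 7
Reactants: 7 (1E)-1-methoxy-2-(4-methylpentyl)-1,3-bis(trimethylsilyloxy)buta-1,3-diene; 14 1-(4,5-dichloro-1-{[2-(trimethylsilyl)ethoxy]methyl}pyrrol-2-yl)prop-2-yn-1-one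
Product: 16 (4,5-dichloro-1-{[2-(trimethylsilyl)ethoxy]methyl}pyrrol-2-yl)[2,4-dihydroxy-3-(4-methylpentyl)phenyl]methanone, via racemic 1,4-cyclohexadiene cycloadduct 15 (not isolated)
Conditions: 7 (2.0 equiv), toluene, argon, 0 °C → rt (45 °C if slow); then 1 M aq. HCl, THF, 0 °C → rt
Reagents that add atoms: none
Why: This is a normal-electron-demand Diels–Alder cycloaddition of the electron-rich bis(silyloxy)diene to the electron-poor terminal ynone followed by eliminative aromatization, the closest known reaction type being the benzannulation of 1-alkoxy-1,3-bis(silyloxy)butadienes with acetylenic ketones and esters to resorcinols. Ring A closes in the [4+2] mode, the four diene carbons joining the two alkyne carbons through C5–C6 and C1–C2, probably asynchronously with C5–C6 leading. The only stereocentre formed, the mixed methyl silyl ketal carbon C2 of 15, is racemic and is erased when dilute acid expels methanol, unveils the C2 carbonyl, hydrolyses the C4 silyl enol ether and lets the cross-conjugated dienone tautomerize to the resorcinol, so no stereocontrol is needed. The selectivity needed is regiochemical: the nucleophilic CH2 terminus of the diene must bond to the β-carbon of the ynone (C6) and the ketene acetal carbon to the acyl-bearing carbon (C1), which the matched polarization of the two partners secures and which places the ketone ortho to the C2 hydroxyl and para to the C4 hydroxyl. The alkyl group on the inner diene carbon favours the s-cis conformer, the unsubstituted alkyne terminus is unhindered, the SEM group removes the N–H that would protonate the ketene acetal, and cold dilute HCl is too mild to cleave the SEM aminal.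

Step 8
Reactants: 16 (4,5-dichloro-1-{[2-(trimethylsilyl)ethoxy]methyl}pyrrol-2-yl)[2,4-dihydroxy-3-(4-methylpentyl)phenyl]methanone
Product: 17 (4,5-dichloro-1H-pyrrol-2-yl)[2,4-dihydroxy-3-(4-methylpentyl)phenyl]methanone
Conditions: n-Bu4NF (1.0 M in THF, 6 equiv), H2NCH2CH2NH2 (5 equiv), THF, 60 °C; aq. NH4Cl work-up
Reagents that add atoms: none
Why: Fluoride-induced SEM cleavage (attack at silicon, fragmentation to ethene and a hemiaminal alkoxide, expulsion of the well-stabilized acyl dichloropyrrolide with loss of formaldehyde) is standard for electron-poor N-SEM pyrroles; the phenols merely sit as phenoxides and ethylenediamine should trap formaldehyde before it can hydroxymethylate C5 of ring A.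

Compound list
1 | methyl acetoacetate | COC(=O)CC(C)=O | starting material
2 | 1-bromo-4-methylpentane | CC(C)CCCBr | starting material
3 | sodium (2Z)-4-methoxy-4-oxobut-2-en-2-olate (sodium enolate of 1) | COC(=O)/C=C(/C)[O-].[Na+] | intermediate (not isolated)
4 | methyl 2-acetyl-6-methylheptanoate (racemic) | COC(=O)C(CCCC(C)C)C(C)=O | intermediate
5 | methyl (2Z)-2-(4-methylpentyl)-3-(trimethylsilyloxy)but-2-enoate | COC(=O)/C(CCCC(C)C)=C(/C)O[Si](C)(C)C | intermediate
6 | lithium (1Z)-1-methoxy-2-(4-methylpentyl)-3-(trimethylsilyloxy)buta-1,3-dien-1-olate | CO/C([O-])=C(/CCCC(C)C)C(=C)O[Si](C)(C)C.[Li+] | intermediate (not isolated)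
7 | (1E)-1-methoxy-2-(4-methylpentyl)-1,3-bis(trimethylsilyloxy)buta-1,3-diene | CO/C(O[Si](C)(C)C)=C(/CCCC(C)C)C(=C)O[Si](C)(C)C | intermediate
8 | 4,5-dichloro-1H-pyrrole-2-carboxylic acid | OC(=O)c1cc(Cl)c(Cl)[nH]1 | starting material
9 | 4,5-dichloro-N-methoxy-N-methyl-1H-pyrrole-2-carboxamide | CON(C)C(=O)c1cc(Cl)c(Cl)[nH]1 | intermediate
10 | sodium 2,3-dichloro-5-[methoxy(methyl)carbamoyl]pyrrol-1-ide | CON(C)C(=O)c1cc(Cl)c(Cl)[n-]1.[Na+] | intermediate (not isolated)
11 | 4,5-dichloro-N-methoxy-N-methyl-1-{[2-(trimethylsilyl)ethoxy]methyl}pyrrole-2-carboxamide | CON(C)C(=O)c1cc(Cl)c(Cl)n1COCC[Si](C)(C)C | intermediate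
12 | ethynylmagnesium bromide | C#C[Mg]Br | starting material
13 | bromomagnesium 1-(4,5-dichloro-1-{[2-(trimethylsilyl)ethoxy]methyl}pyrrol-2-yl)-1-[methoxy(methyl)amino]prop-2-yn-1-olate (racemic, chelated) | C#CC(O[Mg]Br)(N(C)OC)c1cc(Cl)c(Cl)n1COCC[Si](C)(C)C | intermediate (not isolated)
14 | 1-(4,5-dichloro-1-{[2-(trimethylsilyl)ethoxy]methyl}pyrrol-2-yl)prop-2-yn-1-one | C#CC(=O)c1cc(Cl)c(Cl)n1COCC[Si](C)(C)C | intermediate
15 | (4,5-dichloro-1-{[2-(trimethylsilyl)ethoxy]methyl}pyrrol-2-yl)[6-methoxy-5-(4-methylpentyl)-4,6-bis(trimethylsilyloxy)cyclohexa-1,4-dien-1-yl]methanone (racemic) | COC1(O[Si](C)(C)C)C(CCCC(C)C)=C(O[Si](C)(C)C)CC=C1C(=O)c1cc(Cl)c(Cl)n1COCC[Si](C)(C)C | intermediate (not isolated)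
16 | (4,5-dichloro-1-{[2-(trimethylsilyl)ethoxy]methyl}pyrrol-2-yl)[2,4-dihydroxy-3-(4-methylpentyl)phenyl]methanone | CC(C)CCCc1c(O)ccc(C(=O)c2cc(Cl)c(Cl)n2COCC[Si](C)(C)C)c1O | intermediate
17 | (4,5-dichloro-1H-pyrrol-2-yl)[2,4-dihydroxy-3-(4-methylpentyl)phenyl]methanone | CC(C)CCCc1c(O)ccc(C(=O)c2cc(Cl)c(Cl)[nH]2)c1O | target

Total step count: 8. Longest linear sequence: 5 steps (steps 1, 2, 3, 7, 8 or steps 4, 5, 6, 7, 8).

Steps most likely to fail

1. Step 7. The donor-substituted ynone may react slowly, so that the moisture-sensitive diene is lost by protodesilylation before it cycloadds. Open-chain conjugate addition without ring closure, or partial retention of the C2 oxygen as a methyl ether, could also reduce the return. The fallback replaces the cycloaddition with an aryllithium acylation; it sets out from 2 and 11 and rejoins the route at 16. Resorcinol is protected with MOMCl/i-Pr2NEt as 1,3-bis(methoxymethoxy)benzene F1. n-BuLi (THF, 0 °C) should metalate between the two acetal oxygens to give [2,6-bis(methoxymethoxy)phenyl]lithium F2, which is alkylated with bromide 2 to 1,3-bis(methoxymethoxy)-2-(4-methylpentyl)benzene F3. A second directed ortho-lithiation (n-BuLi/TMEDA) should give [2,4-bis(methoxymethoxy)-3-(4-methylpentyl)phenyl]lithium F4, which is added at −78 °C to Weinreb amide 11 to give (4,5-dichloro-1-{[2-(trimethylsilyl)ethoxy]methyl}pyrrol-2-yl)[2,4-bis(methoxymethoxy)-3-(4-methylpentyl)phenyl]methanone F5. HCl in MeOH at rt to 40 °C then removes both MOM groups and delivers 16.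

2. Step 8. Formaldehyde released during SEM cleavage may be captured by the electron-rich C5 position of ring A (hydroxymethylation or methylene bridging), or the cleavage may stall at partial conversion. The fallback masks the phenols first and cleaves SEM by acidolysis; it sets out from 16 and rejoins at 17. Ac2O/pyridine with catalytic DMAP gives 4-(4,5-dichloro-1-{[2-(trimethylsilyl)ethoxy]methyl}pyrrole-2-carbonyl)-2-(4-methylpentyl)-1,3-phenylene diacetate F6, whose ring A is deactivated and has no free ortho hydroxyl. CF3CO2H in CH2Cl2 at rt should then give 4-[4,5-dichloro-1-(hydroxymethyl)pyrrole-2-carbonyl]-2-(4-methylpentyl)-1,3-phenylene diacetate F7. NH3 in MeOH at rt finally removes both acetates and the N-hydroxymethyl group, sequestering formaldehyde as its ammonia adduct, to give 17.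

3. Step 6. Conjugate addition of the liberated N,O-dimethylhydroxylamine to the ynone during the quench, or base-induced oligomerization of the terminal ynone, may erode the product. The fallback avoids the amine by going through the aldehyde oxidation level; it sets out from 11 and rejoins at 14. i-Bu2AlH (THF, −78 °C) reduces the Weinreb amide to 4,5-dichloro-1-{[2-(trimethylsilyl)ethoxy]methyl}pyrrole-2-carbaldehyde F8, which is purified. Addition of 12 at 0 °C gives racemic 1-(4,5-dichloro-1-{[2-(trimethylsilyl)ethoxy]methyl}pyrrol-2-yl)prop-2-yn-1-ol F9, and MnO2 in CH2Cl2 at rt oxidizes this propargylic alcohol to 14 under neutral conditions.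

Further compounds
F1 | step 7 | 1,3-bis(methoxymethoxy)benzene | COCOc1cccc(OCOC)c1
F2 | step 7 | [2,6-bis(methoxymethoxy)phenyl]lithium | [Li]c1c(OCOC)cccc1OCOC
F3 | step 7 | 1,3-bis(methoxymethoxy)-2-(4-methylpentyl)benzene | CC(C)CCCc1c(OCOC)cccc1OCOC
F4 | step 7 | [2,4-bis(methoxymethoxy)-3-(4-methylpentyl)phenyl]lithium | [Li]c1ccc(OCOC)c(CCCC(C)C)c1OCOC
F5 | step 7 | (4,5-dichloro-1-{[2-(trimethylsilyl)ethoxy]methyl}pyrrol-2-yl)[2,4-bis(methoxymethoxy)-3-(4-methylpentyl)phenyl]methanone | CC(C)CCCc1c(OCOC)ccc(C(=O)c2cc(Cl)c(Cl)n2COCC[Si](C)(C)C)c1OCOC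
F6 | step 8 | 4-(4,5-dichloro-1-{[2-(trimethylsilyl)ethoxy]methyl}pyrrole-2-carbonyl)-2-(4-methylpentyl)-1,3-phenylene diacetate | CC(C)CCCc1c(OC(C)=O)ccc(C(=O)c2cc(Cl)c(Cl)n2COCC[Si](C)(C)C)c1OC(C)=O
F7 | step 8 | 4-[4,5-dichloro-1-(hydroxymethyl)pyrrole-2-carbonyl]-2-(4-methylpentyl)-1,3-phenylene diacetate | CC(C)CCCc1c(OC(C)=O)ccc(C(=O)c2cc(Cl)c(Cl)n2CO)c1OC(C)=O
F8 | step 6 | 4,5-dichloro-1-{[2-(trimethylsilyl)ethoxy]methyl}pyrrole-2-carbaldehyde | O=Cc1cc(Cl)c(Cl)n1COCC[Si](C)(C)C
F9 | step 6 | 1-(4,5-dichloro-1-{[2-(trimethylsilyl)ethoxy]methyl}pyrrol-2-yl)prop-2-yn-1-ol (racemic) | C#CC(O)c1cc(Cl)c(Cl)n1COCC[Si](C)(C)C
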